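The quinone ring is disconnected, at the resorcinol oxidation level, into a four-membered ring and an alkyne. Heating 4-chloro-3-methylcyclobut-2-enone with a siloxy-1,4-diyne should open the cyclobutenone to a vinylketene, add the ynol ether, and expand the resulting 4-vinylcyclobutenone by two carbons to a pentasubstituted phenol. The step exploits the adjacent C5–Cl/C6–CH3 pair of the quinone (cyclobutenone C4 and C3) and the meta oxygens at C2 and C4 flanking the side-chain carbon C3 (the alkyne carbons supply C2 and C3); the unsubstituted C1 is oxidised last. The 2-butynyl arm then joins a (2S,3S,4R)-trimethylcyclohexanone aldehyde by hydrozirconation and asymmetric alkenylzinc addition.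

Key step: step 5

Remark on numbering: in the quinone, C1(=O) lies between C2(OH) and C6(CH3), and C4(=O) between C3 (side chain) and C5(Cl).

Remark on stereochemistry: the target carries E-alkene, (S)-carbinol and a (1S,2S,6R)-1,2,6-trimethyl-3-oxocyclohexyl group. The methyl alpha to the ketone is trans to the quaternary methyl, which is judged to be the less stable epimer. It is therefore set under kinetic control (step 12), and no later step uses a base able to enolise the ketone.

Remark on compound 5: it is racemic; its stereocentre is lost in step 5.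

Step 1
Reactants: 1 trichloroacetyl chloride; 2 propyne
Product: 4 4,4-dichloro-3-methylcyclobut-2-en-1-one, via dichloroketene 3 (not isolated)
Conditions: Zn/Cu couple, Et2O, 0 °C → rt (propyne condensed in, closed vessel)
Reagents that add atoms: none
Why: Zinc dechlorination of 1 gives dichloroketene, whose [2+2] cycloaddition with a terminal alkyne places the alkyne substituent at C3 next to the CCl2 carbon (dichloroketene–alkyne cycloaddition).

Step 2
Reactants: 4 4,4-dichloro-3-methylcyclobut-2-en-1-one
Product: 5 4-chloro-3-methylcyclobut-2-en-1-one (racemic)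
Conditions: Zn dust (1.1 equiv), AcOH, TMEDA, EtOH, −10 °C, stopped at the monochloride
Reagents that add atoms: none
Why: The first chlorine of an alpha,alpha-dichloro ketone is removed by zinc much faster than the second, so one equivalent at low temperature should stop at the monochloride (partial reductive dehalogenation).

Step 3
Reactants: 6 1-bromobut-2-yne; 7 ethynylmagnesium bromide (excess)
Product: 8 hexa-1,4-diyne
Conditions: CuCl (5 mol%), THF, rt → 50 °C; used as a distilled solution
Reagents that add atoms: none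
Why: Copper-catalysed SN2 coupling of a propargylic bromide with an alkynyl Grignard reagent gives the skipped diyne.

Step 4
Reactants: 8 hexa-1,4-diyne
Product: 11 triisopropyl(hexa-1,4-diyn-1-yloxy)silane, via lithium acetylide 9 (not isolated), via lithium ynolate 10 (not isolated)
Conditions: n-BuLi, THF, −78 °C; LiOOt-Bu (from t-BuOOH and LiN(SiMe3)2), −78 → 0 °C; i-Pr3SiOTf, −78 °C
Reagents that add atoms: tert-butyl hydroperoxide, used as its lithium salt, CC(C)(C)OO; triisopropylsilyl triflate CC(C)[Si](OS(=O)(=O)C(F)(F)F)(C(C)C)C(C)C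
Why: Only the terminal alkyne is deprotonated at −78 °C, the acetylide carbon is oxidised by the electrophilic oxygen of the lithium peroxide to the ynolate, and the bulky silyl triflate silylates it on oxygen (acetylide-to-ynolate oxidation and O-silylation).

Step 5
Reactants: 5 4-chloro-3-methylcyclobut-2-en-1-one; 11 triisopropyl(hexa-1,4-diyn-1-yloxy)silane
Product: 16 2-(but-2-yn-1-yl)-6-chloro-5-methyl-3-[(triisopropylsilyl)oxy]phenol, via chlorovinylketene 12 (not isolated), via 4-vinylcyclobutenone 13 (not isolated), via dienylketene 14 (not isolated), via cyclohexadienone 15 (not isolated)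
Conditions: toluene (degassed), 80 °C, then 110 °C
Reagents that add atoms: none
Why: Thermal 4π electrocyclic opening of 5 (chlorine rotating outward) gives vinylketene 12, whose ketene C=C adds the ynol ether in a [2+2] cycloaddition to 13; 4π opening of 13 gives dienylketene 14, which closes to dienone 15 and enolises to phenol 16. The closest known reaction type is the Danheiser benzannulation of cyclobutenones with siloxyalkynes; in net terms the two alkyne carbons are inserted between C1 and C2 of the cyclobutenone. The transient four-membered ring of 13 closes by ketene–alkyne [2+2] cycloaddition and the six-membered ring by thermal disrotatory 6π electrocyclisation between the ketene carbon and the CHCl terminus. No stereocentre survives: those of 5, 13 and 15 are lost on aromatisation. The step needs regiocontrol in the ketene–alkyne union, secured by bonding of the nucleophilic beta-carbon of the ynol ether to the ketene carbonyl carbon, which puts the silyloxy carbon meta to the phenol oxygen and the butynyl carbon between them. It also needs chemoselectivity for the ynol ether over the unactivated internal alkyne and retention of chlorine, which holds because 15 carries a hydrogen on the chlorinated carbon and aromatises by enolisation.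

Step 6
Reactants: 16 2-(but-2-yn-1-yl)-6-chloro-5-methyl-3-[(triisopropylsilyl)oxy]phenol
Product: 17 tert-butyl{2-(but-2-yn-1-yl)-6-chloro-5-methyl-3-[(triisopropylsilyl)oxy]phenoxy}dimethylsilane
Conditions: t-BuMe2SiOTf, 2,6-lutidine, CH2Cl2, 0 °C
Reagents that add atoms: tert-butyldimethylsilyl triflate CC(C)(C)[Si](C)(C)OS(=O)(=O)C(F)(F)F
Why: O-Silylation of the hindered phenol by the silyl triflate masks the acidic hydroxyl before the zirconium hydride and organozinc reagents of step 14.

Step 7
Reactants: 18 propanal; 19 but-3-en-2-one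
Product: 20 (2R)-2-methyl-5-oxohexanal
Conditions: (S)-2-[methoxy(diphenyl)methyl]pyrrolidine (5 mol%), ethyl 3,4-dihydroxybenzoate (20 mol%), neat, 4 °C
Reagents that add atoms: none
Why: The E-enamine of propanal is shielded on one face by the diarylmethyl ether group of the (S)-catalyst, so the Michael addition to the enone should set the (R) centre (organocatalytic enamine Michael addition).

Step 8
Reactants: 20 (2R)-2-methyl-5-oxohexanal
Product: 21 (4R)-4-methylcyclohex-2-en-1-one
Conditions: LiOH, i-PrOH, 0 °C → rt
Reagents that add atoms: none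
Why: Intramolecular aldol condensation of the methyl ketone onto the aldehyde closes the cyclohexenone, the mild hydroxide keeping erosion of the adjacent stereocentre small.

Step 9
Reactants: 21 (4R)-4-methylcyclohex-2-en-1-one
Product: 22 trimethyl{[(3S,4R)-3,4-dimethylcyclohex-1-en-1-yl]oxy}silane
Conditions: MeMgBr, CuBr·SMe2 (10 mol%), Me3SiCl, THF, −78 °C
Reagents that add atoms: methylmagnesium bromide C[Mg]Br; chlorotrimethylsilane C[Si](C)(C)Cl
Why: Copper-catalysed conjugate addition with in situ silylation traps the enolate as the silyl enol ether, the methyl entering trans to the C4 methyl (of no consequence, since C3 becomes sp2 in step 10).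

Step 10
Reactants: 22 trimethyl{[(3S,4R)-3,4-dimethylcyclohex-1-en-1-yl]oxy}silane
Product: 23 (4R)-3,4-dimethylcyclohex-2-en-1-one
Conditions: Pd(OAc)2 (1.05 equiv), MeCN, rt
Reagents that add atoms: none
Why: Saegusa–Ito oxidation, in which palladation at C2 and beta-hydride elimination of the C3 hydrogen regenerate the enone now bearing the C3 methyl, leaving C4 untouched.

Step 11
Reactants: 23 (4R)-3,4-dimethylcyclohex-2-en-1-one
Product: 24 trimethyl{[(3S,4R)-3,4-dimethyl-3-(prop-2-en-1-yl)cyclohex-1-en-1-yl]oxy}silane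
Conditions: allylMgBr, CuBr·SMe2 (1.1 equiv), Me3SiCl, THF, −78 °C
Reagents that add atoms: allylmagnesium bromide C=CC[Mg]Br; chlorotrimethylsilane C[Si](C)(C)Cl
Why: Silyl-chloride-promoted conjugate addition of the allylcopper reagent builds the quaternary centre by axial attack anti to the adjacent C4 methyl, so the two ring methyls end up cis, and the enolate is trapped regiospecifically as the C1–C2 silyl enol ether.

Step 12
Reactants: 24 trimethyl{[(3S,4R)-3,4-dimethyl-3-(prop-2-en-1-yl)cyclohex-1-en-1-yl]oxy}silane
Product: 26 (2S,3S,4R)-2,3,4-trimethyl-3-(prop-2-en-1-yl)cyclohexan-1-one, via lithium enolate 25 (not isolated)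
Conditions: MeLi, THF, 0 °C; then MeI, HMPA, −78 → −20 °C
Reagents that add atoms: iodomethane CI
Why: MeLi cleaves the silyl enol ether to the regiodefined lithium enolate, which is C-methylated axially on the face anti to the pseudoaxial quaternary methyl, that is syn to the allyl group, giving the (2S) kinetic epimer (regiospecific enolate alkylation).

Step 13
Reactants: 26 (2S,3S,4R)-2,3,4-trimethyl-3-(prop-2-en-1-yl)cyclohexan-1-one
Product: 28 2-[(1S,2S,6R)-1,2,6-trimethyl-3-oxocyclohexyl]acetaldehyde, via ozonide 27 (not isolated)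
Conditions: O3, CH2Cl2, −78 °C; then PPh3, −78 °C → rt; used promptly
Reagents that add atoms: ozone [O-][O+]=O
Why: Ozonolysis with reductive work-up cleaves the terminal alkene to the aldehyde under neutral conditions that leave the ketone and its epimerisable alpha-centre alone.

Step 14
Reactants: 17 tert-butyl{2-(but-2-yn-1-yl)-6-chloro-5-methyl-3-[(triisopropylsilyl)oxy]phenoxy}dimethylsilane; 28 2-[(1S,2S,6R)-1,2,6-trimethyl-3-oxocyclohexyl]acetaldehyde
Product: 31 (2S,3S,4R)-3-{(2S,3E)-5-[2-(tert-butyldimethylsilyloxy)-3-chloro-4-methyl-6-(triisopropylsilyloxy)phenyl]-2-hydroxy-3-methylpent-3-en-1-yl}-2,3,4-trimethylcyclohexan-1-one, via alkenylzirconocene 29 (not isolated), via alkenylzinc 30 (not isolated)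
Conditions: Cp2Zr(H)Cl (slight excess), CH2Cl2, rt; Me2Zn, toluene, −65 °C; (2R)-(+)-3-exo-morpholinoisoborneol (10 mol%), then 28, −30 → 0 °C; aq NH4Cl
Reagents that add atoms: none
Why: syn-Hydrozirconation puts zirconium on the less hindered, methyl-bearing alkyne carbon and fixes the E geometry, and after Zr-to-Zn transmetalation the amino-alcohol-catalysed addition to the aldehyde (not the ketone) should deliver the alkenyl group to the Re face, setting the (S) carbinol under ligand control (asymmetric alkenylzinc addition).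

Step 15
Reactants: 31 the bis-silyl ether from step 14
Product: 32 (2S,3S,4R)-3-[(2S,3E)-5-(3-chloro-2,6-dihydroxy-4-methylphenyl)-2-hydroxy-3-methylpent-3-en-1-yl]-2,3,4-trimethylcyclohexan-1-one
Conditions: Bu4NF, AcOH, THF, 0 °C
Reagents that add atoms: none
Why: Fluoride cleaves both aryl silyl ethers while the acetic acid buffer keeps the medium non-basic, so the ketone alpha-centre and the allylic alcohol should survive (desilylation).

Step 16
Reactants: 32 the resorcinol from step 15
Product: 33 5-chloro-2-hydroxy-3-{(2E,4S)-4-hydroxy-3-methyl-5-[(1S,2S,6R)-1,2,6-trimethyl-3-oxocyclohexyl]pent-2-en-1-yl}-6-methylcyclohexa-2,5-diene-1,4-dione (target)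
Conditions: (KO3S)2NO (2.2 equiv), KH2PO4 buffer, acetone/H2O, 0 °C → rt; acidified to pH 3 on work-up
Reagents that add atoms: potassium nitrosodisulfonate [O]N(S(=O)(=O)[O-])S(=O)(=O)[O-].[K+].[K+]
Why: Teuber oxidation, in which the nitrosodisulfonate radical oxidises the resorcinol at its only unsubstituted ring carbon, para to one hydroxyl, to the 2-hydroxy-1,4-benzoquinone without touching the secondary alcohol, the alkene or the ketone.

Compound list
1 | trichloroacetyl chloride | ClC(=O)C(Cl)(Cl)Cl | starting material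
2 | propyne | CC#C | starting material
3 | dichloroketene | ClC(Cl)=C=O | intermediate
4 | 4,4-dichloro-3-methylcyclobut-2-en-1-one | CC1=CC(=O)C1(Cl)Cl | intermediate
5 | 4-chloro-3-methylcyclobut-2-en-1-one (racemic) | CC1=CC(=O)C1Cl | intermediate
6 | 1-bromobut-2-yne | CC#CCBr | starting material
7 | ethynylmagnesium bromide | C#C[Mg]Br | starting material
8 | hexa-1,4-diyne | CC#CCC#C | intermediate
9 | lithium hexa-1,4-diyn-1-ide | [Li]C#CCC#CC | intermediate
10 | lithium hexa-1,4-diyn-1-olate | [Li]OC#CCC#CC | intermediate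
11 | triisopropyl(hexa-1,4-diyn-1-yloxy)silane | CC#CCC#CO[Si](C(C)C)(C(C)C)C(C)C | intermediate
12 | (3E)-4-chloro-3-methylbuta-1,3-dien-1-one | O=C=C/C(C)=C/Cl | intermediate
13 | 2-(but-2-yn-1-yl)-4-[(1E)-1-chloroprop-1-en-2-yl]-3-[(triisopropylsilyl)oxy]cyclobut-2-en-1-one (racemic) | O=C1C(CC#CC)=C(O[Si](C(C)C)(C(C)C)C(C)C)C1/C(C)=C/Cl | intermediate
14 | (3E,5E)-2-(but-2-yn-1-yl)-6-chloro-5-methyl-3-[(triisopropylsilyl)oxy]hexa-1,3,5-trien-1-one | O=C=C(CC#CC)/C(O[Si](C(C)C)(C(C)C)C(C)C)=C\C(C)=C\Cl | intermediate
15 | 2-(but-2-yn-1-yl)-6-chloro-5-methyl-3-[(triisopropylsilyl)oxy]cyclohexa-2,4-dien-1-one (racemic) | O=C1C(CC#CC)=C(O[Si](C(C)C)(C(C)C)C(C)C)C=C(C)C1Cl | intermediate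
16 | 2-(but-2-yn-1-yl)-6-chloro-5-methyl-3-[(triisopropylsilyl)oxy]phenol | CC#CCc1c(O)c(Cl)c(C)cc1O[Si](C(C)C)(C(C)C)C(C)C | intermediate
17 | tert-butyl{2-(but-2-yn-1-yl)-6-chloro-5-methyl-3-[(triisopropylsilyl)oxy]phenoxy}dimethylsilane | CC#CCc1c(O[Si](C)(C)C(C)(C)C)c(Cl)c(C)cc1O[Si](C(C)C)(C(C)C)C(C)C | intermediate
18 | propanal | CCC=O | starting material
19 | but-3-en-2-one | CC(=O)C=C | starting material
20 | (2R)-2-methyl-5-oxohexanal | O=C[C@H](C)CCC(C)=O | intermediate
21 | (4R)-4-methylcyclohex-2-en-1-one | O=C1C=C[C@H](C)CC1 | intermediate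
22 | trimethyl{[(3S,4R)-3,4-dimethylcyclohex-1-en-1-yl]oxy}silane | C[Si](C)(C)OC1=C[C@@H](C)[C@H](C)CC1 | intermediate
23 | (4R)-3,4-dimethylcyclohex-2-en-1-one | O=C1C=C(C)[C@H](C)CC1 | intermediate
24 | trimethyl{[(3S,4R)-3,4-dimethyl-3-(prop-2-en-1-yl)cyclohex-1-en-1-yl]oxy}silane | C[Si](C)(C)OC1=C[C@@](C)(CC=C)[C@H](C)CC1 | intermediate
25 | lithium (3S,4R)-3,4-dimethyl-3-(prop-2-en-1-yl)cyclohex-1-en-1-olate | [Li]OC1=C[C@@](C)(CC=C)[C@H](C)CC1 | intermediate
26 | (2S,3S,4R)-2,3,4-trimethyl-3-(prop-2-en-1-yl)cyclohexan-1-one | O=C1[C@@H](C)[C@@](C)(CC=C)[C@H](C)CC1 | intermediate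
27 | (2S,3S,4R)-2,3,4-trimethyl-3-(1,2,4-trioxolan-3-ylmethyl)cyclohexan-1-one (ozonide, mixture at the trioxolane carbon) | O=C1[C@@H](C)[C@@](C)(CC2OCOO2)[C@H](C)CC1 | intermediate
28 | 2-[(1S,2S,6R)-1,2,6-trimethyl-3-oxocyclohexyl]acetaldehyde | O=C1[C@@H](C)[C@@](C)(CC=O)[C@H](C)CC1 | intermediate
29 | chlorobis(cyclopentadienyl){(2E)-4-[2-(tert-butyldimethylsilyloxy)-3-chloro-4-methyl-6-(triisopropylsilyloxy)phenyl]but-2-en-2-yl}zirconium | C/C(=C\Cc1c(O[Si](C)(C)C(C)(C)C)c(Cl)c(C)cc1O[Si](C(C)C)(C(C)C)C(C)C)[Zr](Cl)(C1C=CC=C1)C1C=CC=C1 | intermediate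
30 | {(2E)-4-[2-(tert-butyldimethylsilyloxy)-3-chloro-4-methyl-6-(triisopropylsilyloxy)phenyl]but-2-en-2-yl}(methyl)zinc | C/C(=C\Cc1c(O[Si](C)(C)C(C)(C)C)c(Cl)c(C)cc1O[Si](C(C)C)(C(C)C)C(C)C)[Zn]C | intermediate
31 | (2S,3S,4R)-3-{(2S,3E)-5-[2-(tert-butyldimethylsilyloxy)-3-chloro-4-methyl-6-(triisopropylsilyloxy)phenyl]-2-hydroxy-3-methylpent-3-en-1-yl}-2,3,4-trimethylcyclohexan-1-one | CC(C)[Si](C(C)C)(C(C)C)Oc1cc(C)c(Cl)c(O[Si](C)(C)C(C)(C)C)c1C/C=C(\C)[C@@H](O)C[C@@]2(C)[C@H](C)CCC(=O)[C@H]2C | intermediate
32 | (2S,3S,4R)-3-[(2S,3E)-5-(3-chloro-2,6-dihydroxy-4-methylphenyl)-2-hydroxy-3-methylpent-3-en-1-yl]-2,3,4-trimethylcyclohexan-1-one | Oc1cc(C)c(Cl)c(O)c1C/C=C(\C)[C@@H](O)C[C@@]2(C)[C@H](C)CCC(=O)[C@H]2C | intermediate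
33 | 5-chloro-2-hydroxy-3-{(2E,4S)-4-hydroxy-3-methyl-5-[(1S,2S,6R)-1,2,6-trimethyl-3-oxocyclohexyl]pent-2-en-1-yl}-6-methylcyclohexa-2,5-diene-1,4-dione | CC1=C(Cl)C(=O)C(C/C=C(\C)[C@@H](O)C[C@@]2(C)[C@H](C)CCC(=O)[C@H]2C)=C(O)C1=O | target

Total step count: 16. Longest linear sequence: 10 steps (steps 7 to 16); the arene branch (steps 1 to 6) joins at step 14.

Steps most likely to fail

Step 5. The chlorovinylketene may be lost by oligomerisation or dehydrochlorination before the ynol ether intercepts it, or the cascade may stall at the vinylcyclobutenone. The fallback sets out from 4 (and uses 11) and moves the chlorine to a later stage. Exhaustive reductive dechlorination of 4 (excess Zn dust, AcOH, TMEDA, EtOH, rt) should give 3-methylcyclobut-2-en-1-one F1. Heating F1 with 11 in toluene at 80 °C, the parent case of the same two-carbon ring expansion, should give 2-(but-2-yn-1-yl)-5-methyl-3-[(triisopropylsilyl)oxy]phenol F2. Amine-catalysed ortho-selective chlorination (SO2Cl2, catalytic 2,2,6,6-tetramethylpiperidine, toluene, 0 °C) should then place chlorine next to the free hydroxyl, the para position being screened by the flanking silyloxy and methyl groups. The route is rejoined at 16.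

Step 2. The reduction may run on to the chlorine-free cyclobutenone, or hydrogen may be delivered at C2 with shift of the double bond to give the 2-chloro isomer. The fallback sets out from 2 and reaches the monochloro level directly by a keteniminium–alkyne [2+2] cycloaddition. 2-Chloro-N,N-dimethylacetamide with Tf2O and 2,4,6-collidine in 1,2-dichloroethane should give N-(2-chloroethenylidene)-N-methylmethanaminium triflate F3, which adds propyne 2 to give N-(4-chloro-3-methylcyclobut-2-en-1-ylidene)-N-methylmethanaminium triflate F4. Aqueous hydrolysis of F4 comes back to the route at 5.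

Step 14. Regiocontrol in the hydrozirconation may be incomplete, and facial selectivity in the alkenylzinc addition to an alpha-unbranched aliphatic aldehyde may be poor. The fallback sets out from 17 and separates the two problems. Hydrozirconation as before, followed by iodinolysis (I2, THF, 0 °C), should give tert-butyl{6-chloro-2-[(2E)-3-iodobut-2-en-1-yl]-5-methyl-3-[(triisopropylsilyl)oxy]phenoxy}dimethylsilane F5, from which any regioisomer can be removed by chromatography. Nozaki–Hiyama–Kishi coupling of F5 with 28 (CrCl2, catalytic NiCl2, chiral oxazoline–sulfonamide ligand, Et3N, THF, rt) is chemoselective for the aldehyde over the ketone. The carbinol epimers should be separable, and the route is rejoined at 31.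

Further compounds
F1 | step 5 | 3-methylcyclobut-2-en-1-one | CC1=CC(=O)C1
F2 | step 5 | 2-(but-2-yn-1-yl)-5-methyl-3-[(triisopropylsilyl)oxy]phenol | CC#CCc1c(O)cc(C)cc1O[Si](C(C)C)(C(C)C)C(C)C
F3 | step 2 | N-(2-chloroethenylidene)-N-methylmethanaminium triflate | ClC=C=[N+](C)C.[O-]S(=O)(=O)C(F)(F)F
F4 | step 2 | N-(4-chloro-3-methylcyclobut-2-en-1-ylidene)-N-methylmethanaminium triflate (racemic) | CC1=CC(=[N+](C)C)C1Cl.[O-]S(=O)(=O)C(F)(F)F
F5 | step 14 | tert-butyl{6-chloro-2-[(2E)-3-iodobut-2-en-1-yl]-5-methyl-3-[(triisopropylsilyl)oxy]phenoxy}dimethylsilane | C/C(I)=C\Cc1c(O[Si](C)(C)C(C)(C)C)c(Cl)c(C)cc1O[Si](C(C)C)(C(C)C)C(C)C
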